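## Structural features

Dehydroglyasperin D is an isoflav-3-ene: benzene ring A is fused through C4a and C8a to a 2H-pyran ring C (O1, C2H2, C3=C4), and C3 carries the 2,4-dihydroxyphenyl ring B. Ring A is pentasubstituted with all substituents contiguous: O1 on C8a, C4 on C4a, methoxy on C5, the 3-methylbut-2-enyl (prenyl) chain on C6 and methoxy on C7, so that only C8 bears hydrogen. The molecule has no stereocentre, so no stereocentres adjoin; the C3=C4 bond is held cis by ring C, and the one sp3 centre that appears on the way (the C4 carbinol) is racemic and is erased when ring C closes. The fragile parts are the stilbene-like C3=C4 bond of the chromene, the prenyl alkene and the free resorcinol of ring B. Protonation of the chromene at C3 gives a C4 cation stabilised by the oxygens on C5, C7 and C8a, which opens the way to hydride transfer between chromene molecules and to attack by O2'; the prenyl group is sensitive to acid and electrophiles and the resorcinol to oxidants, so the end of the route should use neither acid nor oxidant. The real difficulty is the regiochemistry of ring A: three oxygens must be told apart (two methyl ethers and the ring oxygen) and the prenyl group must sit between the two methoxy groups and not on C8. The key step exploits the alternating oxygen pattern C5/C7/C8a with carbon substituents on C4a and C6: C5–O is traced to a ketene carbonyl, C7–OMe to an enol ether and C8a–O to an ynol ether, so ring A can be assembled from two open-chain pieces by forming C7–C8, C4a–C5, C8–C8a and C5–C6.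

## Logic of the disconnections

29 to 28: the two O–allyl bonds on ring B are cut. The resorcinol is unmasked last and under neutral conditions because neither it nor the chromene tolerates acid or oxidants. The gain is that O2' stays blocked while ring C is formed. The forward step must spare the cyclic allylic ether C2–O1 and the prenyl group.

28 to 26: the O1–C2 bond is cut and the C4–O bond is restored, with silyl groups on O8a and on the C4 oxygen. An ortho-quinone methide (27) with a vinyl group on the methide carbon closes by oxa-6π electrocyclisation, so ring C and the C3=C4 bond come at the right oxidation level from an open chain. The forward step demands that only O8a is set free, which is why C5–O is already a methyl ether.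

26 to 25: the O–CH3 bond at C5 is cut. The ring-forming step necessarily delivers C5–O as a free phenol while O8a arrives silylated, so methylation at this point differentiates the two oxygens flanking C4a. The forward step must alkylate a doubly flanked phenol without silyl loss and without expelling the benzylic silyloxy group.

25 to 10 and 20: C7–C8, C4a–C5, C8–C8a and C5–C6 are cut. This reduces the pentasubstituted arene to two acyclic fragments of similar size in which every substituent position is fixed by connectivity. The forward step needs a regioselective ketene–ynol ether union and tolerance of the skipped diene, the 1,1-disubstituted alkene and the allyl ethers.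

10 to 8: the C1=N2 bond is cut. A methyl ketone is the safest precursor of a diazomethyl ketone; the forward step needs kinetic deprotonation of the methyl group in preference to the doubly allylic CH2.

8 to 6 (through 7): the C1–C2 bond (methyl to carbonyl) is cut. An ester is taken to the methyl ketone without over-addition; the forward step needs a mono-addition device.

6 to 4: the enol O–CH3 bond is cut. This leads back to an α-keto ester that can enolise only towards C3; the forward step must alkylate on oxygen and give the Z enol ether.

4 to 1 and 2 (through 3): the bond between the keto carbon and the homoprenyl chain is cut. Two inexpensive starting materials result; the forward step must stop at mono-addition.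

20 to 18: the C–O bond of the ynol ether and its O–Si bond are cut. A terminal alkyne is the simplest precursor; the forward step must oxygenate an acetylide and trap the ynolate on oxygen.

18 to 17: the O–Si bond on the carbinol oxygen is cut (protecting group).

17 to 15 and 16: the bond between the carbinol carbon (the future C4) and the alkyne is cut. This gives an enal and an acetylide; the forward step needs 1,2-addition.

15 to 13 and 13 to 12: the bond between the future C3 and the formyl carbon is cut, leading back through a sulfonylhydrazone to an aryl methyl ketone. The forward step needs a regiodefined 1-arylvinyl anion.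

12 to 11: the two O–allyl bonds are cut, leading to the commercial dihydroxy ketone.

## Other disconnections considered

Alternative 1: Cut of C4–C4a, O1–C2 and one C3–C bond to a one-carbon unit. In the forward sense the enol ether formed from the arylacetaldehyde acetal A2 attacks triethyl orthoformate A3 under a boron Lewis acid, and the resulting 2-arylmalonaldehyde equivalent condenses with the symmetrical phenol A1 under a strong protic acid to give the chromenylium tetrafluoroborate A4. Hydride delivery to C2 would then give 28.
- In favour: very short and convergent, cheap components, and no regiochemical question in the ring closure because both ortho positions of A1 and both ends of the three-carbon unit are equivalent.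
- Against: strongly acidic conditions in the presence of the prenyl alkene; a product at the wrong oxidation level, whose reduction must choose C2 over C4; and the ring A problem is only moved into the preparation of A1.
- Comparison: on step economy this alternative is the better of the two (roughly nine steps in all against fourteen). On structure it relies on a preformed ring A, whereas the chosen plan builds it. On mechanism it is cationic where the chosen plan is pericyclic, acid-free and arrives directly at the chromene oxidation level.

Alternative 2: Cut of C8a–O1, C4a–C4 and O1–C2. A fluoride source releases the C4a–C8a aryne from the silyl triflate A5; the aldehyde C=O of the enal A6 adds across it, the adduct opens to an ortho-quinone methide of the same type as 27, and oxa-6π closure gives the bis(methoxymethyl) ether A7.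
- In favour: three bonds and ring C in one neutral step, the correct oxidation level, and no late differentiation of O5 from O8a because the C5 methyl ether is already present; on these points it is the better plan. The polarisation of the 3-alkoxy aryne directs oxygen to C8a, so on regiochemistry it is the equal of the chosen plan, and the final electrocyclisation is the same.
- Against: A5 is itself a pentasubstituted benzene that needs several steps from A1; the aryne can be diverted by ene reactions or by the enal acting through its alkene; the enal polymerises easily under basic fluoride; and A7 needs acid for deprotection (using 15 instead of A6 would give 28 and remove this last objection).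
- Comparison: the step count would be somewhat lower than for the chosen plan, but the ring A regiochemistry is not solved by the key step.

Alternative 3: Cut of C4–C4a. Constant-current anodic oxidation of the aryl 2-arylallyl ether A8 in a buffered perchlorate electrolyte couples the terminal alkene carbon to ring A, closes ring C and oxidises further to the chromenylium perchlorate A9. Reduction at C2 and desilylation would lead to 29.
- In favour: A8 comes from A1 by simple O-alkylation, no organometallic reagent is needed, and the final deprotection would use fluoride only, which equals the mildness of the chosen end game.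
- Against: the oxidation passes through the oxidation level of the target and beyond, so a reduction must follow; three electron-rich π systems and the prenyl alkene compete at the anode; organic perchlorates are an explosion hazard; and the regiochemistry of hydride addition is open.
- Comparison: shorter than the chosen plan and therefore better on step economy, but weaker on chemoselectivity and safety, and again dependent on a preformed ring A.

Key step: step 11

Remark on the chemistry: all compounds carrying the C4 carbinol centre are racemic (the centre is destroyed in step 13); ring B is carried as its bis(allyl) ether so that no acid is needed at the end; and the diazoketone is reached by deacylative diazo transfer so that diazomethane is avoided. The skeletons of the two benzannulation partners and of the benzannulation product are otherwise unchanged.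

## Route

Step 1
Reactants: 1 5-bromo-2-methylpent-2-ene; 2 diethyl oxalate
Product: 4 ethyl 6-methyl-2-oxohept-5-enoate, via 4-methylpent-3-enylmagnesium bromide 3 (not isolated)
Conditions: Mg, THF, rt to 40 °C; then added to 2 (2 equiv), THF, −78 °C; aq. NH4Cl
Reagents that add atoms: none
Why: Grignard formation and mono-acylation by a dialkyl oxalate; inverse addition at −78 °C to excess oxalate keeps the reaction at the mono-adduct stage, and the homoallylic Grignard reagent does not rearrange.

Step 2
Reactants: 4 ethyl 6-methyl-2-oxohept-5-enoate
Product: 6 ethyl (2Z)-2-methoxy-6-methylhepta-2,5-dienoate, via potassium enolate 5 (not isolated)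
Conditions: 4 added to KN(SiMe3)2 (1.05 equiv), THF–DMPU, −78 °C; MeOTs, −78 to 0 °C
Reagents that add atoms: methyl p-toluenesulfonate, COS(=O)(=O)c1ccc(C)cc1
Why: O-alkylation of an ambident potassium enolate by a hard sulfonate ester in a dipolar medium; enolisation is possible only towards C3, and the enolate with the chain anti to the ester group places methoxy and chain cis (Z). One equivalent of base avoids deprotonation at the doubly allylic C4.

Step 3
Reactants: 6 ethyl (2Z)-2-methoxy-6-methylhepta-2,5-dienoate
Product: 8 (3Z)-3-methoxy-7-methylocta-3,6-dien-2-one, via Weinreb amide 7 (not isolated)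
Conditions: MeNHOMe·HCl (1.5 equiv), i-PrMgCl (3.0 equiv), THF, −20 °C; then MeMgBr, −20 to 0 °C; aq. NH4Cl
Reagents that add atoms: methylmagnesium bromide, C[Mg]Br
Why: Weinreb ketone synthesis run in one pot: the chloromagnesium amide converts the ester into 7 and MeMgBr adds once because the chelated adduct survives until the quench. The donor-substituted enoate is a poor conjugate acceptor.

Step 4
Reactants: 8 (3Z)-3-methoxy-7-methylocta-3,6-dien-2-one
Product: 10 (3Z)-1-diazo-3-methoxy-7-methylocta-3,6-dien-2-one, via trifluoroacetyl diketone 9 (not isolated)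
Conditions: LiN(SiMe3)2, THF, −78 °C; CF3CO2CH2CF3, −78 °C; aq. HCl wash; then 4-acetamidobenzenesulfonyl azide, Et3N, H2O (1 equiv), MeCN, rt
Reagents that add atoms: 4-acetamidobenzenesulfonyl azide, CC(=O)Nc1ccc(cc1)S(=O)(=O)N=[N+]=[N-]
Why: Detrifluoroacetylative (Regitz-type) diazo transfer: kinetic deprotonation of the methyl group, Claisen-type trifluoroacetylation to 9 and transfer of N2 with loss of the trifluoroacetyl group. This avoids diazomethane and the pyrazoline formation that diazoalkanes risk with enoyl chlorides.

Step 5
Reactants: 11 2',4'-dihydroxyacetophenone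
Product: 12 1-[2,4-bis(allyloxy)phenyl]ethanone
Conditions: allyl bromide (2.5 equiv), K2CO3, DMF, 60 °C
Reagents that add atoms: allyl bromide, C=CCBr
Why: Williamson etherification of both phenols; warming in DMF overcomes the hydrogen bond of the 2'-hydroxyl to the ketone.

Step 6
Reactants: 12 1-[2,4-bis(allyloxy)phenyl]ethanone
Product: 13 N'-{(1E)-1-[2,4-bis(allyloxy)phenyl]ethylidene}-2,4,6-triisopropylbenzenesulfonohydrazide
Conditions: 2,4,6-triisopropylbenzenesulfonohydrazide, MeOH, HCl (cat.), rt
Reagents that add atoms: 2,4,6-triisopropylbenzenesulfonohydrazide, NNS(=O)(=O)c1c(C(C)C)cc(C(C)C)cc1C(C)C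
Why: Acid-catalysed hydrazone condensation at room temperature, where the hindered sulfonohydrazide is stable; the E isomer places the N–H syn to the methyl group as the next step requires.

Step 7
Reactants: 13 N'-{(1E)-1-[2,4-bis(allyloxy)phenyl]ethylidene}-2,4,6-triisopropylbenzenesulfonohydrazide
Product: 15 2-[2,4-bis(allyloxy)phenyl]prop-2-enal, via 1-arylvinyllithium 14 (not isolated)
Conditions: n-BuLi (2.1 equiv), THF, −78 to 0 °C; DMF, −78 to 0 °C; aq. NH4Cl
Reagents that add atoms: N,N-dimethylformamide, CN(C)C=O
Why: Shapiro reaction: the hydrazone dianion loses sulfinate and N2 on warming to give 14 regiospecifically (only the methyl group has α-hydrogens), and formylation with DMF gives the 2-arylacrolein. The hindered sulfonyl group prevents metalation of the reagent's own ring.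

Step 8
Reactants: 15 2-[2,4-bis(allyloxy)phenyl]prop-2-enal; 16 ethynylmagnesium bromide
Product: 17 racemic 2-[2,4-bis(allyloxy)phenyl]pent-1-en-4-yn-3-ol
Conditions: THF, −78 to 0 °C; aq. NH4Cl (15 used freshly prepared)
Reagents that add atoms: none
Why: 1,2-addition of an alkynyl Grignard reagent to an enal; the new carbinol centre is formed racemic and needs no control because it is destroyed in step 13.

Step 9
Reactants: 17 racemic 2-[2,4-bis(allyloxy)phenyl]pent-1-en-4-yn-3-ol
Product: 18 racemic tert-butyl({2-[2,4-bis(allyloxy)phenyl]pent-1-en-4-yn-3-yl}oxy)dimethylsilane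
Conditions: t-BuMe2SiCl, imidazole, DMF, rt
Reagents that add atoms: tert-butyldimethylsilyl chloride, CC(C)(C)[Si](C)(C)Cl
Why: Standard silylation of a secondary alcohol; the silyl ether survives the amide base and peroxide of step 10 and is a poor leaving group until ring C is to be closed.

Step 10
Reactants: 18 racemic tert-butyl({2-[2,4-bis(allyloxy)phenyl]pent-1-en-4-yn-3-yl}oxy)dimethylsilane
Product: 20 racemic tert-butyl({2-[2,4-bis(allyloxy)phenyl]-5-[(triisopropylsilyl)oxy]pent-1-en-4-yn-3-yl}oxy)dimethylsilane, via lithium ynolate 19 (not isolated)
Conditions: LiN(SiMe3)2 (2.2 equiv), THF, −78 °C; t-BuOOH (anhydrous, in decane), −78 to 0 °C; i-Pr3SiOTf, −78 °C; pentane/aq. NaHCO3; Et3N-deactivated silica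
Reagents that add atoms: tert-butyl hydroperoxide, CC(C)(C)OO; triisopropylsilyl trifluoromethanesulfonate, CC(C)[Si](C(C)C)(C(C)C)OS(=O)(=O)C(F)(F)F
Why: Electrophilic oxygenation of a lithium acetylide by lithium tert-butyl peroxide gives ynolate 19, which the hard, bulky silyl triflate traps on oxygen; the amide base is too weak to remove the propargylic hydrogen.

Step 11
Reactants: 10 (3Z)-1-diazo-3-methoxy-7-methylocta-3,6-dien-2-one; 20 racemic tert-butyl({2-[2,4-bis(allyloxy)phenyl]-5-[(triisopropylsilyl)oxy]pent-1-en-4-yn-3-yl}oxy)dimethylsilane
Product: 25 racemic 2-{2-[2,4-bis(allyloxy)phenyl]-1-[(tert-butyldimethylsilyl)oxy]prop-2-enyl}-5-methoxy-6-(3-methylbut-2-enyl)-3-[(triisopropylsilyl)oxy]phenol, via vinylketene 21 (not isolated), via 4-vinylcyclobutenone 22 (not isolated), via dienylketene 23 (not isolated), via cyclohexa-2,4-dienone 24 (not isolated)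
Conditions: hν (medium-pressure Hg lamp, Pyrex, λ > 300 nm), degassed ClCH2CH2Cl, rt, 10 (1.3 equiv) added slowly; then 80 °C; crude 25 taken on
Reagents that add atoms: none
Why: Photolysis releases N2 from 10 and the alkenyl group shifts to the former diazo carbon (photochemical Wolff rearrangement, C7–C8), giving vinylketene 21; the Z geometry holds the prenyl chain trans to the ketene so that it cannot add intramolecularly. The nucleophilic carbon of ynol ether 20 (the one bearing the side chain) attacks the ketene carbonyl carbon and the siloxy carbon closes onto the ketene α-carbon, a polar stepwise [2+2] whose orientation follows from the polarisation of both partners and forms C4a–C5 and C8–C8a in the four-membered ring of 22. Strain drives conrotatory 4π opening of 22 (thermally or under continued irradiation) to dienylketene 23, and disrotatory 6π electrocyclisation closes the six-membered ring A through C5–C6 to give 24, which tautomerises to phenol 25. The closest known reaction type is the Danheiser benzannulation in its photochemical diazoketone form with siloxyalkynes, which gives resorcinol monosilyl ethers. No lasting stereocentre is created: the carbinol centre of 20 is carried through racemic and the sp3 centres of 22 and 24 disappear. The step needs chemoselective capture of the ketene by the ynol ether in preference to the styrene, allyl and prenyl alkenes, which the far higher nucleophilicity of the siloxyalkyne and irradiation above 300 nm should secure. It also needs a thermal stage no hotter than 80 °C so that the free C5 phenol does not expel the benzylic silyloxy group.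

Step 12
Reactants: 25 racemic 2-{2-[2,4-bis(allyloxy)phenyl]-1-[(tert-butyldimethylsilyl)oxy]prop-2-enyl}-5-methoxy-6-(3-methylbut-2-enyl)-3-[(triisopropylsilyl)oxy]phenol
Product: 26 racemic tert-butyl{2-[2,4-bis(allyloxy)phenyl]-1-[2,4-dimethoxy-3-(3-methylbut-2-enyl)-6-(triisopropylsilyloxy)phenyl]prop-2-enyloxy}dimethylsilane
Conditions: MeI (excess), K2CO3, acetone, rt to 40 °C; MeI removed before step 13
Reagents that add atoms: methyl iodide, CI
Why: Williamson O-methylation of the only free phenol; the weak base and low temperature leave the hindered aryl silyl ether in place, and methyl transfer to the phenoxide should outrun expulsion of the benzylic silyloxy group.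

Step 13
Reactants: 26 racemic tert-butyl{2-[2,4-bis(allyloxy)phenyl]-1-[2,4-dimethoxy-3-(3-methylbut-2-enyl)-6-(triisopropylsilyloxy)phenyl]prop-2-enyloxy}dimethylsilane
Product: 28 3-[2,4-bis(allyloxy)phenyl]-5,7-dimethoxy-6-(3-methylbut-2-enyl)-2H-chromene, via o-quinone methide 27 (not isolated)
Conditions: Bu4NF (3 equiv), degassed THF, 0 to 40 °C; aq. NH4Cl
Reagents that add atoms: none
Why: Fluoride cleaves the aryl O–Si bond and the C8a phenoxide expels the benzylic oxygen (as silanolate, or as hydroxide once that silyl ether has also been cleaved) to give o-quinone methide 27, whose vinyl group lies syn to the carbonyl and away from the C5 methoxy group, so that oxa-6π electrocyclisation closes ring C. C5–O is methylated and O2' is allylated, so no other oxygen can close; the racemic carbinol centre is destroyed here.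

Step 14
Reactants: 28 3-[2,4-bis(allyloxy)phenyl]-5,7-dimethoxy-6-(3-methylbut-2-enyl)-2H-chromene
Product: 29 dehydroglyasperin D, 4-[5,7-dimethoxy-6-(3-methylbut-2-enyl)-2H-chromen-3-yl]benzene-1,3-diol
Conditions: Pd(PPh3)4 (5 mol %), morpholine, degassed THF, rt, argon
Reagents that add atoms: none
Why: Tsuji–Trost-type deallylation: zerovalent palladium ionises the two unsubstituted O-allyl groups to π-allyl complexes that morpholine intercepts under neutral conditions. The ring C allylic ether is trisubstituted and 2-aryl-substituted and should ionise far more slowly; the prenyl group is inert.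

## Compound list

1 | 5-bromo-2-methylpent-2-ene | CC(C)=CCCBr | starting material
2 | diethyl oxalate | CCOC(=O)C(=O)OCC | starting material
3 | (4-methylpent-3-enyl)magnesium bromide | CC(C)=CCC[Mg]Br | intermediate
4 | ethyl 6-methyl-2-oxohept-5-enoate | CCOC(=O)C(=O)CCC=C(C)C | intermediate
5 | potassium (2Z)-1-ethoxy-6-methyl-1-oxohepta-2,5-dien-2-olate | [K+].CCOC(=O)/C([O-])=C/CC=C(C)C | intermediate
6 | ethyl (2Z)-2-methoxy-6-methylhepta-2,5-dienoate | CCOC(=O)/C(OC)=C/CC=C(C)C | intermediate
7 | (2Z)-N,2-dimethoxy-N,6-dimethylhepta-2,5-dienamide | CON(C)C(=O)/C(OC)=C/CC=C(C)C | intermediate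
8 | (3Z)-3-methoxy-7-methylocta-3,6-dien-2-one | CC(=O)/C(OC)=C/CC=C(C)C | intermediate
9 | (5Z)-1,1,1-trifluoro-5-methoxy-9-methyldeca-5,8-diene-2,4-dione | O=C(CC(=O)/C(OC)=C/CC=C(C)C)C(F)(F)F | intermediate
10 | (3Z)-1-diazo-3-methoxy-7-methylocta-3,6-dien-2-one | [N-]=[N+]=CC(=O)/C(OC)=C/CC=C(C)C | intermediate
11 | 2',4'-dihydroxyacetophenone | CC(=O)c1ccc(O)cc1O | starting material
12 | 1-[2,4-bis(allyloxy)phenyl]ethanone | CC(=O)c1ccc(OCC=C)cc1OCC=C | intermediate
13 | N'-{(1E)-1-[2,4-bis(allyloxy)phenyl]ethylidene}-2,4,6-triisopropylbenzenesulfonohydrazide | C/C(=N\NS(=O)(=O)c1c(C(C)C)cc(C(C)C)cc1C(C)C)c1ccc(OCC=C)cc1OCC=C | intermediate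
14 | {1-[2,4-bis(allyloxy)phenyl]ethenyl}lithium | [Li]C(=C)c1ccc(OCC=C)cc1OCC=C | intermediate
15 | 2-[2,4-bis(allyloxy)phenyl]prop-2-enal | C=C(C=O)c1ccc(OCC=C)cc1OCC=C | intermediate
16 | ethynylmagnesium bromide | C#C[Mg]Br | starting material
17 | racemic 2-[2,4-bis(allyloxy)phenyl]pent-1-en-4-yn-3-ol | C#CC(O)C(=C)c1ccc(OCC=C)cc1OCC=C | intermediate
18 | racemic tert-butyl({2-[2,4-bis(allyloxy)phenyl]pent-1-en-4-yn-3-yl}oxy)dimethylsilane | C#CC(O[Si](C)(C)C(C)(C)C)C(=C)c1ccc(OCC=C)cc1OCC=C | intermediate
19 | racemic lithium 4-[2,4-bis(allyloxy)phenyl]-3-[(tert-butyldimethylsilyl)oxy]pent-4-en-1-yn-1-olate | [Li+].[O-]C#CC(O[Si](C)(C)C(C)(C)C)C(=C)c1ccc(OCC=C)cc1OCC=C | intermediate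
20 | racemic tert-butyl({2-[2,4-bis(allyloxy)phenyl]-5-[(triisopropylsilyl)oxy]pent-1-en-4-yn-3-yl}oxy)dimethylsilane | C=C(c1ccc(OCC=C)cc1OCC=C)C(O[Si](C)(C)C(C)(C)C)C#CO[Si](C(C)C)(C(C)C)C(C)C | intermediate
21 | (3Z)-3-methoxy-7-methylocta-1,3,6-trien-1-one | O=C=C/C(OC)=C/CC=C(C)C | intermediate
22 | 2-{2-[2,4-bis(allyloxy)phenyl]-1-[(tert-butyldimethylsilyl)oxy]prop-2-enyl}-4-[(1Z)-1-methoxy-5-methylhexa-1,4-dienyl]-3-[(triisopropylsilyl)oxy]cyclobut-2-en-1-one (mixture of diastereomers) | O=C1C(C(O[Si](C)(C)C(C)(C)C)C(=C)c2ccc(OCC=C)cc2OCC=C)=C(O[Si](C(C)C)(C(C)C)C(C)C)C1/C(OC)=C/CC=C(C)C | intermediate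
23 | racemic (3E,5Z)-2-{2-[2,4-bis(allyloxy)phenyl]-1-[(tert-butyldimethylsilyl)oxy]prop-2-enyl}-5-methoxy-9-methyl-3-[(triisopropylsilyl)oxy]deca-1,3,5,8-tetraen-1-one | O=C=C(C(O[Si](C)(C)C(C)(C)C)C(=C)c1ccc(OCC=C)cc1OCC=C)/C(O[Si](C(C)C)(C(C)C)C(C)C)=C\C(OC)=C\CC=C(C)C | intermediate
24 | 2-{2-[2,4-bis(allyloxy)phenyl]-1-[(tert-butyldimethylsilyl)oxy]prop-2-enyl}-5-methoxy-6-(3-methylbut-2-enyl)-3-[(triisopropylsilyl)oxy]cyclohexa-2,4-dien-1-one (mixture of diastereomers) | O=C1C(C(O[Si](C)(C)C(C)(C)C)C(=C)c2ccc(OCC=C)cc2OCC=C)=C(O[Si](C(C)C)(C(C)C)C(C)C)C=C(OC)C1CC=C(C)C | intermediate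
25 | racemic 2-{2-[2,4-bis(allyloxy)phenyl]-1-[(tert-butyldimethylsilyl)oxy]prop-2-enyl}-5-methoxy-6-(3-methylbut-2-enyl)-3-[(triisopropylsilyl)oxy]phenol | Oc1c(C(O[Si](C)(C)C(C)(C)C)C(=C)c2ccc(OCC=C)cc2OCC=C)c(O[Si](C(C)C)(C(C)C)C(C)C)cc(OC)c1CC=C(C)C | intermediate
26 | racemic tert-butyl{2-[2,4-bis(allyloxy)phenyl]-1-[2,4-dimethoxy-3-(3-methylbut-2-enyl)-6-(triisopropylsilyloxy)phenyl]prop-2-enyloxy}dimethylsilane | COc1c(C(O[Si](C)(C)C(C)(C)C)C(=C)c2ccc(OCC=C)cc2OCC=C)c(O[Si](C(C)C)(C(C)C)C(C)C)cc(OC)c1CC=C(C)C | intermediate
27 | (6Z)-6-{2-[2,4-bis(allyloxy)phenyl]prop-2-enylidene}-3,5-dimethoxy-4-(3-methylbut-2-enyl)cyclohexa-2,4-dien-1-one | C=C(c1ccc(OCC=C)cc1OCC=C)/C=C2\C(=O)C=C(OC)C(CC=C(C)C)=C2OC | intermediate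
28 | 3-[2,4-bis(allyloxy)phenyl]-5,7-dimethoxy-6-(3-methylbut-2-enyl)-2H-chromene | COc1cc2c(c(OC)c1CC=C(C)C)C=C(c1ccc(OCC=C)cc1OCC=C)CO2 | intermediate
29 | dehydroglyasperin D, 4-[5,7-dimethoxy-6-(3-methylbut-2-enyl)-2H-chromen-3-yl]benzene-1,3-diol | COc1cc2c(c(OC)c1CC=C(C)C)C=C(c1ccc(O)cc1O)CO2 | target

## Step count and least certain steps

Total: 14 steps (steps 1–4 to fragment 1, steps 5–10 to fragment 2, steps 11–14 after the union). Longest linear sequence: 10 steps (steps 5–14 from 11).

Step 11 (key step). The most likely failures are three. First, slow bimolecular capture of 21 by the branched, hindered ynol ether, so that ketene dimerisation or acylation of the newly formed phenol takes over. Second, loss of the benzylic silyloxy group from the free C5 phenol during the thermal stage, followed by ring closure onto the wrong oxygen. Third, competitive light absorption by the aryl-substituted alkene. Fallback, which builds ring C by a phenol–enal annulation on a preformed ring A: it sets out from 15 and returns at 28. Commercial 3,5-dimethoxyphenol F1 is silylated (i-Pr3SiCl, imidazole) to (3,5-dimethoxyphenoxy)triisopropylsilane F2. F2 is lithiated between the two methoxy groups (n-BuLi, THF, 0 °C) and prenylated (CuBr·SMe2 cat., prenyl bromide) to [3,5-dimethoxy-4-(3-methylbut-2-enyl)phenoxy]triisopropylsilane F3. Bu4NF gives 3,5-dimethoxy-4-(3-methylbut-2-enyl)phenol F4, whose two ortho positions are equivalent. Heating F4 with 15 and PhB(OH)2 (propionic acid cat., toluene, reflux) should give 28 through a cyclic aryl boronate, an ortho-quinone methide and oxa-6π closure.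

Step 10. Oxygen transfer to the hindered acetylide may be incomplete, and the ynol silyl ether may be protonated and hydrolysed during work-up or chromatography. Fallback by the Kowalski ester homologation, setting out from 13 and returning at 20. The vinyllithium 14 made as in step 7 is added to ethyl glyoxylate to give racemic ethyl 3-[2,4-bis(allyloxy)phenyl]-2-hydroxybut-3-enoate F5. Silylation (t-BuMe2SiCl, imidazole) gives racemic ethyl 3-[2,4-bis(allyloxy)phenyl]-2-[(tert-butyldimethylsilyl)oxy]but-3-enoate F6. Treatment with CH2Br2 and lithium 2,2,6,6-tetramethylpiperidide at −78 °C, then n-BuLi, then i-Pr3SiCl, gives 20.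

Step 13. Desilylation may stop short of elimination, leaving the benzylic oxygen in place under the basic conditions, or 27 may be captured intermolecularly by phenoxide before it cyclises. Fallback in two separate operations, setting out from 26 and returning at 28. Buffered fluoride (Bu4NF/AcOH, THF, 0 °C) gives racemic 2-{2-[2,4-bis(allyloxy)phenyl]-1-hydroxyprop-2-enyl}-3,5-dimethoxy-4-(3-methylbut-2-enyl)phenol F7. F7 is then dehydrated under neutral conditions through its cyclic phenylboronate (PhB(OH)2, toluene, 80 °C), which fragments to the same ortho-quinone methide.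

Step 2. The enolate may be methylated on carbon or condense with unreacted keto ester, and excess base may move the C5=C6 double bond into conjugation. Fallback without an enolate, setting out from 4 and returning at 6. Ketalisation (HC(OMe)3, MeOH, TsOH cat.) gives ethyl 2,2-dimethoxy-6-methylhept-5-enoate F8, and elimination of methanol with Me3SiOTf and i-Pr2NEt (CH2Cl2, −20 °C to rt) gives 6.

Step 7. n-BuLi or 14 may attack the O-allyl groups (SN2' displacement or carbolithiation) or metalate the ring next to oxygen, and the 2-arylacrolein may polymerise on concentration. Fallback without organolithium reagents, setting out from 12 and returning at 15. Wittig methylenation (Ph3PCH3Br, KOt-Bu, THF) gives 2,4-bis(allyloxy)-1-(prop-1-en-2-yl)benzene F9, and allylic oxidation of the methyl group (SeO2 cat., t-BuOOH, CH2Cl2) gives 15.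

Step 14. Palladium may also ionise the allylic C2–O1 bond of ring C and open it, and the free resorcinol may oxidise in air during isolation. Fallback by hydroalumination and β-elimination instead of π-allyl chemistry, setting out from 28 and returning at 29: NiCl2(dppp) (cat.), i-Bu2AlH, toluene, 0 °C, which releases propene and involves no nucleophile (no new compound, F0).

## Further compounds

F1 | step 11 | 3,5-dimethoxyphenol | COc1cc(O)cc(OC)c1
F2 | step 11 | (3,5-dimethoxyphenoxy)triisopropylsilane | COc1cc(OC)cc(O[Si](C(C)C)(C(C)C)C(C)C)c1
F3 | step 11 | [3,5-dimethoxy-4-(3-methylbut-2-enyl)phenoxy]triisopropylsilane | COc1cc(O[Si](C(C)C)(C(C)C)C(C)C)cc(OC)c1CC=C(C)C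
F4 | step 11 | 3,5-dimethoxy-4-(3-methylbut-2-enyl)phenol | COc1cc(O)cc(OC)c1CC=C(C)C
F5 | step 10 | racemic ethyl 3-[2,4-bis(allyloxy)phenyl]-2-hydroxybut-3-enoate | CCOC(=O)C(O)C(=C)c1ccc(OCC=C)cc1OCC=C
F6 | step 10 | racemic ethyl 3-[2,4-bis(allyloxy)phenyl]-2-[(tert-butyldimethylsilyl)oxy]but-3-enoate | CCOC(=O)C(O[Si](C)(C)C(C)(C)C)C(=C)c1ccc(OCC=C)cc1OCC=C
F7 | step 13 | racemic 2-{2-[2,4-bis(allyloxy)phenyl]-1-hydroxyprop-2-enyl}-3,5-dimethoxy-4-(3-methylbut-2-enyl)phenol | COc1cc(O)c(C(O)C(=C)c2ccc(OCC=C)cc2OCC=C)c(OC)c1CC=C(C)C
F8 | step 2 | ethyl 2,2-dimethoxy-6-methylhept-5-enoate | CCOC(=O)C(OC)(OC)CCC=C(C)C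
F9 | step 7 | 2,4-bis(allyloxy)-1-(prop-1-en-2-yl)benzene | CC(=C)c1ccc(OCC=C)cc1OCC=C
F0 | step 14 | none | none
A1 | alternative 1 | 3,5-dimethoxy-4-(3-methylbut-2-enyl)phenol | COc1cc(O)cc(OC)c1CC=C(C)C
A2 | alternative 1 | 1-(2,2-dimethoxyethyl)-2,4-bis(allyloxy)benzene | COC(OC)Cc1ccc(OCC=C)cc1OCC=C
A3 | alternative 1 | triethyl orthoformate | CCOC(OCC)OCC
A4 | alternative 1 | 3-[2,4-bis(allyloxy)phenyl]-5,7-dimethoxy-6-(3-methylbut-2-enyl)chromenylium tetrafluoroborate | COc1cc2[o+]cc(-c3ccc(OCC=C)cc3OCC=C)cc2c(OC)c1CC=C(C)C.F[B-](F)(F)F
A5 | alternative 2 | 3,5-dimethoxy-4-(3-methylbut-2-enyl)-2-(trimethylsilyl)phenyl trifluoromethanesulfonate | COc1cc(OS(=O)(=O)C(F)(F)F)c([Si](C)(C)C)c(OC)c1CC=C(C)C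
A6 | alternative 2 | 2-[2,4-bis(methoxymethoxy)phenyl]prop-2-enal | C=C(C=O)c1ccc(OCOC)cc1OCOC
A7 | alternative 2 | dehydroglyasperin D bis(methoxymethyl) ether, 3-[2,4-bis(methoxymethoxy)phenyl]-5,7-dimethoxy-6-(3-methylbut-2-enyl)-2H-chromene | COc1cc2c(c(OC)c1CC=C(C)C)C=C(c1ccc(OCOC)cc1OCOC)CO2
A8 | alternative 3 | 1-{3-[3,5-dimethoxy-4-(3-methylbut-2-enyl)phenoxy]prop-1-en-2-yl}-2,4-bis[(tert-butyldimethylsilyl)oxy]benzene | COc1cc(OCC(=C)c2ccc(O[Si](C)(C)C(C)(C)C)cc2O[Si](C)(C)C(C)(C)C)cc(OC)c1CC=C(C)C
A9 | alternative 3 | 3-[2,4-bis(tert-butyldimethylsilyloxy)phenyl]-5,7-dimethoxy-6-(3-methylbut-2-enyl)chromenylium perchlorate | COc1cc2[o+]cc(-c3ccc(O[Si](C)(C)C(C)(C)C)cc3O[Si](C)(C)C(C)(C)C)cc2c(OC)c1CC=C(C)C.[O-]Cl(=O)(=O)=O
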